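**Remark on the chemistry:** the name is read as gymconopin D; the SMILES string defines the structure, which is achiral. No error was found in the structures of the key-step precursors or product, so they are used unchanged.

## Structural features

Gymconopin D consists of three benzene rings and no other ring. Ring A is a 1,2,3,5-tetrasubstituted benzene: C1 carries the CH2CH2 bridge to ring B (a 3-hydroxyphenyl group), C2 carries the CH2 link to ring C (a 4-hydroxyphenyl group), and C3 and C5 carry methoxy groups, so C4 and C6 are the only C–H positions of ring A. There is no stereocentre; the E double bond and the carbinol carbon that appear on the way are transient and are erased at the end. The fragile points are the two free phenols, which must be masked during the organometallic steps, the electron-rich ring A, and any intermediate in which the carbon between ring A and ring C is at the carbinol or cation level, since that cation is stabilised by the C3 and C5 methoxy groups and by the para oxygen of ring C. The real difficulty is regiochemical: two different carbon substituents must sit on the adjacent carbons C1 and C2 next to the C3 methoxy group, a pattern that electrophilic substitution of a 3,5-dimethoxyphenyl unit does not deliver cleanly. The key step uses the fact that the C2 substituent is a single carbon that can be carried as a carboxyl group. In 2,4-dimethoxybenzoic acid this carboxyl group has one ortho neighbour blocked by methoxy (the future C3) and exactly one free ortho C–H (the future C1), so a carboxylate-directed C–H alkenylation can only place the bridge at C1. The same carboxyl carbon afterwards serves as the electrophile that takes up ring C.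

## Logic of the disconnections

**11 from 9.** No skeletal bond is cut. A C=C bond in the bridge, an oxygen on the carbon between ring A and ring C, and two O-benzyl groups are put back. All three are removed by hydrogen over Pd/C, so a single operation finishes the synthesis, passing through 10. The demand on the forward step is one of order: the alkene must be saturated before any acid can ionise the carbinol, because a diarylmethyl cation next to an ortho alkenyl group would be expected to cyclise to an indene.

**9 from 8.** Only the oxidation level of the link carbon changes. The carbinol, not the ketone, is carried into the hydrogenation, because a hindered, donor-substituted diaryl ketone is reduced slowly on Pd/C, whereas the carbinol C–O bond is doubly benzylic and activated. A silane/acid reduction of 8 itself was rejected for the cation reason named above. The forward step needs a small hydride donor and a non-acidic work-up.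

**8 from 4 and 5.** The bond between the carbonyl carbon and ring C is cut. This joins the third ring in one operation and uses the carboxyl carbon of 4 as the future CH2. Direct addition of an aryllithium to the lithium salt of 4 was rejected: the carboxylate is flanked by two ortho substituents, and displacement of a methoxy group ortho to a carboxylate by organolithium reagents is a known competing reaction. Instead 4 is activated as 6 and treated with 7, the magnesium reagent from 5. The demand is clean acyl substitution at a crowded carbonyl without a second addition.

**4 from 3 and 2 (key disconnection).** The bond between C1 of ring A and the first carbon of the bridge is cut. The carboxyl group of 3 directs the metal to its only free ortho C–H, so the contiguous C1/C2/C3 pattern follows from the substitution of a cheap acid, and no halogen has to be installed. The demand is that the carboxyl group survives: protodecarboxylation and lactonisation must be suppressed.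

**2 from 1.** The terminal C=C bond is cut by a Wittig disconnection to the aldehyde and a one-carbon ylide. This gives the alkene partner in one step, with the phenol already protected as the benzyl ether that is removed in the final hydrogenation.

## Other disconnections considered

**Alternative 1:** Ring A itself is taken apart at C6–C1 and C4–C5. In the forward sense the malonate A2 would add to the β-carbon of the α-benzyl enone A1, and the methyl ketone enolate would then close onto an ester group to give the cyclohexane-1,3-dione ester A3. Ester removal, dehydrogenation to the resorcinol A4, double O-methylation and hydrogenolysis of the benzyl ethers would follow.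
- In its favour: the substitution pattern of ring A is written into an acyclic precursor, so no aromatic regiochemistry has to be controlled; the reagents are cheap and no precious metal is needed; the sp3 centres of A3 are irrelevant.
- Against it: A1 is an α-branched, β-alkyl enone and therefore a poor Michael acceptor; its own preparation needs a cross-aldol condensation at the more substituted α-carbon of an unsymmetrical ketone; the oxidative aromatisation of a dialkylated dione can compete with C-methylation, ring halogenation or loss of the benzyl ethers.
- Comparison: on structure the two plans are equal, since both fix the 1,2,3,5 pattern without ambiguity. On cost of reagents and scalability the enolate chemistry is the better. On step economy it is clearly the worse, with about eight or nine operations against five.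

**Alternative 2:** The bond from C2 of ring A to the link carbon is cut, with a temporary oxygen tether. The diarylethanol A5 and the aldehyde A6 would condense under acid to an oxocarbenium ion, which ring A attacks to close the six-membered isochroman A7 (oxa-Pictet–Spengler reaction). Hydrogenolysis of both benzylic C–O bonds and of the benzyl ethers would give the target.
- In its favour: the two ortho positions of the 3,5-dimethoxyphenyl group of A5 are equivalent and each is activated by an ortho and a para methoxy group, so regiochemistry is settled by symmetry; the assembly is convergent; both stereocentres of A7 are erased; A5 is one organometallic addition away from 1.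
- Against it: once the doubly benzylic C–O bond of A7 is cleaved, the remaining oxygen sits on a carbon that is benzylic only to ring B, which has no ortho or para donor, so its hydrogenolysis should be much slower and may need forcing acid or pressure; under the acidic cyclisation conditions A5 can dehydrate to a stilbene.
- Comparison: on structure the regiocontrol is equal to that of the chosen plan. On step economy this alternative is the better by one or two steps. On mechanism the end game is less reliable than in the chosen plan, where the only C–O bond to be hydrogenolysed is doubly benzylic and donor-activated.

**Alternative 3:** The bond between the bridge CH2 and ring B is cut. The redox-active ester A8 would be reduced at the cathode, lose CO2, and the primary radical would be captured by an arylnickel species formed from the iodide A9 to give the dibenzyl ether A10. Hydrogenolysis would complete the synthesis.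
- In its favour: the C(sp3)–C(sp2) bond is formed under mild conditions; ring B enters last, which suits analogue work; no alkene and no carbinol are involved; the final deprotection is the same as in the chosen plan (equal).
- Against it: the cut leaves the actual problem untouched, because A8 already contains ring A with both adjacent carbon substituents and needs its own regiocontrolled synthesis; the 2-arylethyl radical can abstract hydrogen from the neighbouring doubly benzylic CH2 through a six-membered transition state, which would divert material to reduction or to arylation at the wrong carbon; electrochemical equipment is required.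
- Comparison: on mildness and modularity this alternative is the better. On structure it addresses the easiest bond and is the weaker. On step economy it is the longer once the route to A8 is counted.

Key step: step 2

## Route

Step 1
Reactants: 1 3-benzyloxybenzaldehyde
Product: 2 3-benzyloxystyrene
Conditions: Ph3PCH3Br (1.3 equiv), KOtBu (1.25 equiv), THF, 0 °C to rt
Reagents that add atoms: methyltriphenylphosphonium bromide, C[P+](c1ccccc1)(c1ccccc1)c1ccccc1.[Br-]
Why: Wittig methylenation of a non-enolisable aryl aldehyde with the unstabilised ylide is fast and clean; the benzyl ether is inert to KOtBu and a terminal alkene raises no stereochemical question.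

Step 2
Reactants: 3 2,4-dimethoxybenzoic acid; 2 3-benzyloxystyrene (1.3 equiv)
Product: 4 (E)-2-[2-(3-benzyloxyphenyl)ethenyl]-4,6-dimethoxybenzoic acid
Conditions: [Cp*RhCl2]2 (2.5 mol%), Cu(OAc)2·H2O (2.2 equiv), DMF, 90 °C, N2; aq. citric acid work-up
Reagents that add atoms: none
Why: This is a carboxylate-directed oxidative Heck (Fujiwara–Moritani type) reaction, and the closest known reaction type is the ortho-alkenylation of benzoic acids with styrenes under [Cp*RhCl2]2 with an acetate oxidant. The carboxylate of 3 binds trivalent rhodium, acetate-assisted concerted metalation–deprotonation at C6–H gives a five-membered rhodacycle, 2 inserts syn with the aryl group going to the terminal carbon, syn β-hydride elimination releases the alkene, and two Cu(OAc)2 return monovalent rhodium to the trivalent state. No ring is closed and no stereocentre is formed; the only stereo-element is the E geometry, which follows from the syn insertion/syn elimination sequence and from conjugation and is erased in step 5. Site selectivity is needed and is secured by the substrate: of the C–H bonds at C3, C5 and C6 only C6 is ortho to the carboxylate, and the other ortho position carries a methoxy group, so neither regioisomers nor double alkenylation can arise. The step also needs the carboxyl group to be retained, and for that reason a silver-free oxidant and 90 °C are chosen, because silver salts and temperatures well above 100 °C favour protodecarboxylation of ortho-alkoxybenzoic acids. Unlike an acrylate adduct, the styryl product offers no Michael acceptor for lactonisation to a phthalide, and the benzyl ether of 2 carries no directing group and should stay untouched.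

Step 3
Reactants: 4 (E)-2-[2-(3-benzyloxyphenyl)ethenyl]-4,6-dimethoxybenzoic acid; 5 1-benzyloxy-4-bromobenzene
Product: 8 (E)-(4-benzyloxyphenyl){2-[2-(3-benzyloxyphenyl)ethenyl]-4,6-dimethoxyphenyl}methanone, via acyl chloride 6 (not isolated), via 4-benzyloxyphenylmagnesium bromide 7 (not isolated)
Conditions: 4, (COCl)2, cat. DMF, CH2Cl2, 0 °C to rt, evaporate; 5, Mg, THF, reflux; then 7 (1.1 equiv) added to 6, THF, –78 to 0 °C; aq. NH4Cl
Reagents that add atoms: none
Why: Acyl chloride formation with oxalyl chloride and catalytic DMF is followed by acyl substitution with the arylmagnesium bromide (Grignard ketone synthesis). The 2,6-disubstituted ketone is too hindered for a second addition at low temperature, and attack at the C(=O)Cl group is much faster than displacement of the ortho methoxy group.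

Step 4
Reactants: 8 (E)-(4-benzyloxyphenyl){2-[2-(3-benzyloxyphenyl)ethenyl]-4,6-dimethoxyphenyl}methanone
Product: 9 racemic (E)-(4-benzyloxyphenyl){2-[2-(3-benzyloxyphenyl)ethenyl]-4,6-dimethoxyphenyl}methanol
Conditions: LiAlH4, THF, 0 °C to rt; H2O/aq. NaOH work-up; crude product kept free of acid
Reagents that add atoms: none
Why: Hydride reduction of a diaryl ketone with LiAlH4, whose small hydride reaches the hindered carbonyl while the stilbene and the benzyl ethers are inert. The carbinol centre forms as a racemate without control, which is of no consequence because step 5 erases it; the basic work-up avoids ionisation of the donor-stabilised carbinol.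

Step 5
Reactants: 9 racemic (E)-(4-benzyloxyphenyl){2-[2-(3-benzyloxyphenyl)ethenyl]-4,6-dimethoxyphenyl}methanol
Product: 11 gymconopin D 3-(2-{2-[(4-hydroxyphenyl)methyl]-3,5-dimethoxyphenyl}ethyl)phenol, via debenzylated saturated carbinol 10 (not isolated)
Conditions: H2 (1 atm), 10% Pd/C, EtOAc–EtOH, rt; then AcOH (10 vol%), H2, rt
Reagents that add atoms: none
Why: In this heterogeneous catalytic hydrogenation, alkene saturation and O-benzyl hydrogenolysis are fast in neutral medium and lead to 10, whose doubly benzylic C–O bond, activated by three ortho/para oxygen donors, is then hydrogenolysed. Acetic acid is added only after the alkene is gone, so an ionised carbinol has no neighbouring alkene to attack; aryl methyl ethers and phenols are stable at 1 atm and rt.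

## Compound list

1 | 3-benzyloxybenzaldehyde | O=Cc1cccc(OCc2ccccc2)c1 | starting material
2 | 3-benzyloxystyrene | C=Cc1cccc(OCc2ccccc2)c1 | intermediate
3 | 2,4-dimethoxybenzoic acid | COc1ccc(C(=O)O)c(OC)c1 | starting material
4 | (E)-2-[2-(3-benzyloxyphenyl)ethenyl]-4,6-dimethoxybenzoic acid | COc1cc(/C=C/c2cccc(OCc3ccccc3)c2)c(C(=O)O)c(OC)c1 | intermediate
5 | 1-benzyloxy-4-bromobenzene | Brc1ccc(OCc2ccccc2)cc1 | starting material
6 | (E)-2-[2-(3-benzyloxyphenyl)ethenyl]-4,6-dimethoxybenzoyl chloride | COc1cc(/C=C/c2cccc(OCc3ccccc3)c2)c(C(=O)Cl)c(OC)c1 | intermediate
7 | 4-benzyloxyphenylmagnesium bromide | Br[Mg]c1ccc(OCc2ccccc2)cc1 | intermediate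
8 | (E)-(4-benzyloxyphenyl){2-[2-(3-benzyloxyphenyl)ethenyl]-4,6-dimethoxyphenyl}methanone | COc1cc(/C=C/c2cccc(OCc3ccccc3)c2)c(C(=O)c2ccc(OCc3ccccc3)cc2)c(OC)c1 | intermediate
9 | racemic (E)-(4-benzyloxyphenyl){2-[2-(3-benzyloxyphenyl)ethenyl]-4,6-dimethoxyphenyl}methanol | COc1cc(/C=C/c2cccc(OCc3ccccc3)c2)c(C(O)c2ccc(OCc3ccccc3)cc2)c(OC)c1 | intermediate
10 | racemic 3-(2-{2-[hydroxy(4-hydroxyphenyl)methyl]-3,5-dimethoxyphenyl}ethyl)phenol | COc1cc(CCc2cccc(O)c2)c(C(O)c2ccc(O)cc2)c(OC)c1 | intermediate
11 | gymconopin D, 3-(2-{2-[(4-hydroxyphenyl)methyl]-3,5-dimethoxyphenyl}ethyl)phenol | COc1cc(CCc2cccc(O)c2)c(Cc2ccc(O)cc2)c(OC)c1 | target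

## Step count and least certain steps

Total: 5 steps. Longest linear sequence: 5 steps (1 to 2 to 4 to 8 to 9 to 11); 3 and 5 enter as commercial materials in steps 2 and 3.

**Step 2 (key step).** The most likely failures are loss of CO2 from the crowded, electron-rich acid before or after the coupling, and slow metalation because the ortho methoxy group twists the carboxylate out of the ring plane, which would leave time for oxidative oligomerisation of the styrene. Fallback, setting out from 2: Vilsmeier–Haack formylation (POCl3, DMF) of commercial 1-bromo-3,5-dimethoxybenzene F1 should give 2-bromo-4,6-dimethoxybenzaldehyde F2. A Mizoroki–Heck coupling of F2 with 2 (Pd(OAc)2, P(o-tol)3, NaOAc, DMF, 110 °C, zerovalent palladium as the active species) should give (E)-2-[2-(3-benzyloxyphenyl)ethenyl]-4,6-dimethoxybenzaldehyde F3. This forms the same ring A to bridge bond from a C–Br bond instead of a C–H bond. Addition of 7 to F3 (THF, –78 to 0 °C) leads directly to 9, where the route is rejoined; steps 3 and 4 are then not needed.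

**Step 3.** Acyl substitution at a carbonyl flanked by two ortho substituents may be slow. That would allow homocoupling of the magnesium reagent, attack at the ortho methoxy group of the ketone once formed, or acid-induced lactonisation of the stilbene acid during the chloride formation. Fallback, setting out from 4: reduction with LiAlH4 (THF, reflux) to (E)-{2-[2-(3-benzyloxyphenyl)ethenyl]-4,6-dimethoxyphenyl}methanol F4, oxidation with MnO2 (CH2Cl2, rt) to the aldehyde F3 already named under step 2, and addition of 7, which comes back to the route at 9. This costs one more step but replaces the crowded acyl substitution by a simple aldehyde addition.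

**Step 5.** The hydrogenolysis of the carbinol C–O bond may stall after the alkene and the benzyl ethers have reacted. If acid is present too early, ionisation of the carbinol and attack of the cation on the still unsaturated bridge would lead to cyclised material. Fallback, setting out from 9: the hydrogenation is run in neutral medium only and stopped at 10, which is then isolated and reduced by ionic hydrogenation (Et3SiH, CF3CO2H, CH2Cl2, 0 °C). At that stage no alkene is left for the cation to attack, and the route is rejoined at 11. No compound beyond the list is made (entry F0).

**Step 4.** The carbinol may ionise on work-up or on silica, with attack of the cation on the neighbouring alkene or ether formation, and the hindered carbonyl may be reduced incompletely. Fallback, setting out from 8: hydrogenation first (H2, 10% Pd/C, EtOAc, rt) to (4-hydroxyphenyl){2-[2-(3-hydroxyphenyl)ethyl]-4,6-dimethoxyphenyl}methanone F5, then ionic hydrogenation of the ketone (Et3SiH, CF3CO2H, CH2Cl2, 0 °C to rt), which comes back to the route at 11 without passing through the alkenyl carbinol.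

## Further compounds

F1 | step 2 | 1-bromo-3,5-dimethoxybenzene | COc1cc(Br)cc(OC)c1
F2 | step 2 | 2-bromo-4,6-dimethoxybenzaldehyde | COc1cc(Br)c(C=O)c(OC)c1
F3 | step 2 | (E)-2-[2-(3-benzyloxyphenyl)ethenyl]-4,6-dimethoxybenzaldehyde | COc1cc(/C=C/c2cccc(OCc3ccccc3)c2)c(C=O)c(OC)c1
F4 | step 3 | (E)-{2-[2-(3-benzyloxyphenyl)ethenyl]-4,6-dimethoxyphenyl}methanol | COc1cc(/C=C/c2cccc(OCc3ccccc3)c2)c(CO)c(OC)c1
F0 | step 5 | none | none
F5 | step 4 | (4-hydroxyphenyl){2-[2-(3-hydroxyphenyl)ethyl]-4,6-dimethoxyphenyl}methanone | COc1cc(CCc2cccc(O)c2)c(C(=O)c2ccc(O)cc2)c(OC)c1
A1 | alternative 1 | (E)-3-(4-benzyloxybenzyl)-6-(3-benzyloxyphenyl)hex-3-en-2-one | CC(=O)/C(Cc1ccc(OCc2ccccc2)cc1)=C/CCc1cccc(OCc2ccccc2)c1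
A2 | alternative 1 | dimethyl malonate | COC(=O)CC(=O)OC
A3 | alternative 1 | methyl 3-(4-benzyloxybenzyl)-2-[2-(3-benzyloxyphenyl)ethyl]-4,6-dioxocyclohexane-1-carboxylate (diastereomer mixture) | COC(=O)C1C(CCc2cccc(OCc3ccccc3)c2)C(Cc2ccc(OCc3ccccc3)cc2)C(=O)CC1=O
A4 | alternative 1 | 4-(4-benzyloxybenzyl)-5-[2-(3-benzyloxyphenyl)ethyl]benzene-1,3-diol | Oc1cc(O)c(Cc2ccc(OCc3ccccc3)cc2)c(CCc2cccc(OCc3ccccc3)c2)c1
A5 | alternative 2 | racemic 1-(3-benzyloxyphenyl)-2-(3,5-dimethoxyphenyl)ethanol | COc1cc(CC(O)c2cccc(OCc3ccccc3)c2)cc(OC)c1
A6 | alternative 2 | 4-benzyloxybenzaldehyde | O=Cc1ccc(OCc2ccccc2)cc1
A7 | alternative 2 | 1-(4-benzyloxyphenyl)-3-(3-benzyloxyphenyl)-6,8-dimethoxyisochroman (diastereomer mixture) | COc1cc2c(c(OC)c1)C(c1ccc(OCc3ccccc3)cc1)OC(c1cccc(OCc3ccccc3)c1)C2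
A8 | alternative 3 | 1,3-dioxoisoindolin-2-yl 3-[2-(4-benzyloxybenzyl)-3,5-dimethoxyphenyl]propanoate | COc1cc(CCC(=O)ON2C(=O)c3ccccc3C2=O)c(Cc2ccc(OCc3ccccc3)cc2)c(OC)c1
A9 | alternative 3 | 1-benzyloxy-3-iodobenzene | Ic1cccc(OCc2ccccc2)c1
A10 | alternative 3 | 1-[2-(3-benzyloxyphenyl)ethyl]-2-(4-benzyloxybenzyl)-3,5-dimethoxybenzene | COc1cc(CCc2cccc(OCc3ccccc3)c2)c(Cc2ccc(OCc3ccccc3)cc2)c(OC)c1
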